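The route rests on the bond between C2 of the pyranone ring (ring C) and C1' of the prenylated resorcinol ring (ring B). C2 is the β-carbon of the C4 ketone (O1–C2–C3–C4=O), so the skeleton is the conjugate adduct of a flat 5,7-dioxygenated chromone and a B-ring aryl nucleophile. A rhodium-catalysed asymmetric 1,4-addition of the fully geranylated and prenylated arylboronic acid to 5,7-bis(MOM)chromone forms this bond and sets C2 under catalyst control in one operation. The boronic acid comes from resorcinol by three successive directed ortho-metalations. The C3 hydroxyl is then introduced trans to the aryl group by enolate oxidation, and acid removes the four MOM groups.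

Key step: step 6

Remark on the chemistry: geranyl = (2E)-3,7-dimethylocta-2,6-dien-1-yl, prenyl = 3-methylbut-2-en-1-yl, MOM = methoxymethyl. 5,7-Dihydroxychromone, geranyl bromide and prenyl bromide are taken as commercially available.

Step 1
Reactants: 1 resorcinol
Product: 2 1,3-bis(methoxymethoxy)benzene
Conditions: NaH, MOMCl, DMF, 0 °C → rt
Reagents that add atoms: chloromethyl methyl ether (MOMCl), COCCl
Why: Williamson-type O-alkylation of both phenoxides should give the bis-acetal, which serves as protecting group and as director for the following ortho-metalations.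

Step 2
Reactants: 2 1,3-bis(methoxymethoxy)benzene; 3 geranyl bromide
Product: 5 2-geranyl-1,3-bis(methoxymethoxy)benzene, via 2-lithio-1,3-bis(methoxymethoxy)benzene 4 (not isolated)
Conditions: n-BuLi, THF, 0 °C → rt; then CuI (10 mol %), geranyl bromide, −78 °C → rt
Reagents that add atoms: none
Why: Directed ortho-metalation should occur at C2, the position flanked by both OMOM directors, and copper-catalysed SN2 allylation at the primary carbon of geranyl bromide should leave the E-alkene untouched.

Step 3
Reactants: 5 2-geranyl-1,3-bis(methoxymethoxy)benzene; 6 prenyl bromide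
Product: 8 2-geranyl-1,3-bis(methoxymethoxy)-4-prenylbenzene, via 3-geranyl-2,4-bis(methoxymethoxy)phenyllithium 7 (not isolated)
Conditions: n-BuLi, TMEDA, THF, −20 → 0 °C; then CuI (10 mol %), prenyl bromide, −78 °C → rt
Reagents that add atoms: none
Why: A second directed ortho-metalation should take place at C4 (equivalent to C6), where chelation to the OMOM group makes ring lithiation faster than deprotonation of the benzylic–allylic CH2, and the aryllithium is then allylated as in step 2.

Step 4
Reactants: 8 2-geranyl-1,3-bis(methoxymethoxy)-4-prenylbenzene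
Product: 11 [3-geranyl-2,4-bis(methoxymethoxy)-5-prenylphenyl]boronic acid, via 3-geranyl-2,4-bis(methoxymethoxy)-5-prenylphenyllithium 9 (not isolated), via lithium aryl(trimethoxy)borate 10 (not isolated)
Conditions: n-BuLi, TMEDA, THF, −20 → 0 °C; B(OMe)3, −78 °C → rt; sat. aq. NH4Cl
Reagents that add atoms: trimethyl borate, COB(OC)OC; water, O
Why: The third directed ortho-metalation can only occur at the last C–H ortho to an OMOM group, and borate trapping followed by mild hydrolysis (which the MOM ethers tolerate) should give the boronic acid with boron at the future C1'.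

Step 5
Reactants: 12 5,7-dihydroxychromone
Product: 13 5,7-bis(methoxymethoxy)chromone
Conditions: NaH, MOMCl, DMF, 0 °C → rt
Reagents that add atoms: chloromethyl methyl ether (MOMCl), COCCl
Why: Sodium hydride deprotonates both the 7-OH and the hydrogen-bonded 5-OH, so O-alkylation should mask both phenols and remove acidic protons that would quench the arylrhodium species in step 6.

Step 6
Reactants: 11 [3-geranyl-2,4-bis(methoxymethoxy)-5-prenylphenyl]boronic acid; 13 5,7-bis(methoxymethoxy)chromone
Product: 14 (2S)-2-[3-geranyl-2,4-bis(methoxymethoxy)-5-prenylphenyl]-5,7-bis(methoxymethoxy)chroman-4-one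
Conditions: [Rh(OH)((S)-MeO-F12-BIPHEP)]2 (3 mol % Rh), 11 (1.5 equiv, added in portions), toluene/H2O (10:1), 40 °C
Reagents that add atoms: none
Why: Transmetalation of 11 to the Rh(I)–OH complex gives an aryl–rhodium species, the chromone C2=C3 bond coordinates and inserts into the Ar–Rh bond so that C1' is delivered to C2 (the β-carbon of the vinylogous ester), and water protonates the resulting oxa-π-allyl rhodium enolate to release ketone 14 and regenerate Rh–OH. The closest known reaction type is the Hayashi–Miyaura rhodium-catalysed asymmetric 1,4-addition of arylboronic acids to enones, which is established on chromones as a route to 2-arylchroman-4-ones. No ring is closed; the pyranone ring is carried in intact and only C2 changes from sp2 to sp3. The C2 stereocentre is set by the catalyst: the C2-symmetric, electron-poor biaryl bisphosphine (6,6'-dimethoxybiphenyl-2,2'-diyl)bis[bis(3,4,5-trifluorophenyl)phosphine] differentiates the two faces of the flat chromone, and by the quadrant model for (S)-biaryl bisphosphines with cyclic enones the (S)-ligand is expected to give the 2S adduct (the antipodal ligand is used if the sense proves opposite). The step needs 1,4- over 1,2-addition, insertion faster than protodeboronation of the electron-rich ortho-alkoxy boronic acid, and no erosion of C2 by retro-oxa-Michael opening; the electron-poor ligand accelerates insertion, the C4 carbonyl is deactivated and shielded by the 5-OMOM group, 11 is added in portions, and the medium is base-free. The isolated trisubstituted alkenes of the geranyl and prenyl chains do not insert into aryl–rhodium bonds and should remain spectators.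

Step 7
Reactants: 14 (2S)-2-[3-geranyl-2,4-bis(methoxymethoxy)-5-prenylphenyl]-5,7-bis(methoxymethoxy)chroman-4-one
Product: 16 (2R,3R)-3-hydroxy-2-[3-geranyl-2,4-bis(methoxymethoxy)-5-prenylphenyl]-5,7-bis(methoxymethoxy)chroman-4-one, via sodium enolate 15 (not isolated)
Conditions: NaHMDS (1.1 equiv), THF, −78 °C; trans-2-(phenylsulfonyl)-3-phenyloxaziridine, −78 °C; AcOH quench at −78 °C
Reagents that add atoms: trans-2-(phenylsulfonyl)-3-phenyloxaziridine, O=S(=O)(c1ccccc1)N1OC1c1ccccc1
Why: Enolate hydroxylation with an N-sulfonyloxaziridine (Davis oxidation) should deliver oxygen to the planar C3 enolate on the face anti to the bulky C2 aryl group, setting the 2,3-trans (3R) centre by substrate control, while the reagent leaves isolated trisubstituted alkenes alone at −78 °C and the cold, short enolate lifetime and endocyclic C2–O1 bond (poorly aligned with the enolate π-system) suppress ring opening.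

Step 8
Reactants: 16 (2R,3R)-3-hydroxy-2-[3-geranyl-2,4-bis(methoxymethoxy)-5-prenylphenyl]-5,7-bis(methoxymethoxy)chroman-4-one
Product: 17 (2R,3R)-3,5,7-trihydroxy-2-[3-geranyl-2,4-dihydroxy-5-prenylphenyl]chroman-4-one
Conditions: 3 M aq. HCl/MeOH (1:4), 45 °C, monitored closely
Reagents that add atoms: none
Why: Acid-catalysed acetal methanolysis should cleave all four aryl MOM ethers under conditions routinely tolerated by ortho-prenylated phenols, and neither C2 nor C3 of the trans-dihydroflavonol is expected to epimerise in mild acid.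

Compound list
1 | resorcinol (benzene-1,3-diol) | Oc1cccc(O)c1 | starting material
2 | 1,3-bis(methoxymethoxy)benzene | COCOc1cccc(OCOC)c1 | intermediate
3 | geranyl bromide [(2E)-1-bromo-3,7-dimethylocta-2,6-diene] | CC(C)=CCC/C(C)=C/CBr | starting material
4 | 2-lithio-1,3-bis(methoxymethoxy)benzene | COCOc1cccc(OCOC)c1[Li] | intermediate
5 | 2-geranyl-1,3-bis(methoxymethoxy)benzene | CC(C)=CCC/C(C)=C/Cc1c(OCOC)cccc1OCOC | intermediate
6 | prenyl bromide (1-bromo-3-methylbut-2-ene) | CC(C)=CCBr | starting material
7 | 3-geranyl-2,4-bis(methoxymethoxy)phenyllithium | CC(C)=CCC/C(C)=C/Cc1c(OCOC)ccc([Li])c1OCOC | intermediate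
8 | 2-geranyl-1,3-bis(methoxymethoxy)-4-prenylbenzene | CC(C)=CCC/C(C)=C/Cc1c(OCOC)ccc(CC=C(C)C)c1OCOC | intermediate
9 | 3-geranyl-2,4-bis(methoxymethoxy)-5-prenylphenyllithium | CC(C)=CCC/C(C)=C/Cc1c(OCOC)c([Li])cc(CC=C(C)C)c1OCOC | intermediate
10 | lithium [3-geranyl-2,4-bis(methoxymethoxy)-5-prenylphenyl]trimethoxyborate | CC(C)=CCC/C(C)=C/Cc1c(OCOC)c([B-](OC)(OC)OC)cc(CC=C(C)C)c1OCOC.[Li+] | intermediate
11 | [3-geranyl-2,4-bis(methoxymethoxy)-5-prenylphenyl]boronic acid | CC(C)=CCC/C(C)=C/Cc1c(OCOC)c(B(O)O)cc(CC=C(C)C)c1OCOC | intermediate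
12 | 5,7-dihydroxychromone (5,7-dihydroxy-4H-chromen-4-one) | O=c1ccoc2cc(O)cc(O)c12 | starting material
13 | 5,7-bis(methoxymethoxy)chromone | O=c1ccoc2cc(OCOC)cc(OCOC)c12 | intermediate
14 | (2S)-2-[3-geranyl-2,4-bis(methoxymethoxy)-5-prenylphenyl]-5,7-bis(methoxymethoxy)chroman-4-one | CC(C)=CCC/C(C)=C/Cc1c(OCOC)c(CC=C(C)C)cc([C@H]2Oc3cc(OCOC)cc(OCOC)c3C(=O)C2)c1OCOC | intermediate
15 | sodium (2S)-enolate of 14 (sodium 2-aryl-5,7-bis(methoxymethoxy)-2H-chromen-4-olate) | CC(C)=CCC/C(C)=C/Cc1c(OCOC)c(CC=C(C)C)cc([C@H]2Oc3cc(OCOC)cc(OCOC)c3C([O-])=C2)c1OCOC.[Na+] | intermediate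
16 | (2R,3R)-3-hydroxy-2-[3-geranyl-2,4-bis(methoxymethoxy)-5-prenylphenyl]-5,7-bis(methoxymethoxy)chroman-4-one | CC(C)=CCC/C(C)=C/Cc1c(OCOC)c(CC=C(C)C)cc([C@H]2Oc3cc(OCOC)cc(OCOC)c3C(=O)[C@@H]2O)c1OCOC | intermediate
17 | (2R,3R)-3,5,7-trihydroxy-2-[3-geranyl-2,4-dihydroxy-5-prenylphenyl]chroman-4-one | CC(C)=CCC/C(C)=C/Cc1c(O)c(CC=C(C)C)cc([C@H]2Oc3cc(O)cc(O)c3C(=O)[C@@H]2O)c1O | target

Total step count: 8. Longest linear sequence: 7 steps (steps 1, 2, 3, 4, 6, 7, 8 from resorcinol).

Steps most likely to fail

Step 6. Protodeboronation of the electron-rich, ortho-alkoxy boronic acid may outrun migratory insertion into the deactivated 5,7-dioxygenated chromone, and the hindered aryl group may lower conversion or facial discrimination. The fallback sets out from 8 and returns at 14. Aryllithium 9 is generated as in step 4 and transmetalated with ZnCl2 to [3-geranyl-2,4-bis(methoxymethoxy)-5-prenylphenyl]zinc chloride F1. Rhodium/(S)-BINAP-catalysed 1,4-addition of F1 to 13 in THF in the presence of TMSCl should then give, under strictly aprotic conditions that exclude protodemetalation, the (2S)-2-aryl-5,7-bis(methoxymethoxy)-4-(trimethylsilyloxy)-2H-chromene F2. Brief treatment with aqueous citric acid in THF hydrolyses the silyl enol ether to 14.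

Step 7. The enolate may undergo β-elimination of the ring phenoxide (retro-oxa-Michael opening), which would erode the C2 configuration, or oxygen transfer may show incomplete facial selectivity. The fallback sets out from 14 and returns at 16. Soft enolisation with TBSOTf/Et3N in CH2Cl2 at 0 °C avoids a free enolate and should give the (2S)-2-aryl-4-(tert-butyldimethylsilyloxy)-5,7-bis(methoxymethoxy)-2H-chromene F3. Rubottom-type oxidation of F3 with the neutral N-sulfonyloxaziridine in CHCl3 at rt to 40 °C, anti to the C2 aryl group and with 1,4-silyl shift, should give the (2R,3R)-3-(tert-butyldimethylsilyloxy)-2-aryl-5,7-bis(methoxymethoxy)chroman-4-one F4. HF·pyridine in THF at 0 °C removes the silyl group to give 16.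

Step 8. Brønsted acid may promote cyclisation of the liberated phenols onto the adjacent prenyl or geranyl alkenes, or cationic cyclisation of the geranyl chain, during acetal cleavage. The fallback sets out from 16 and returns at 17. TMSOTf/2,2'-bipyridyl in MeCN at 0 °C exchanges the four aryl MOM ethers for trimethylsilyl ethers under buffered, non-acidic conditions and silylates the 3-OH, giving the (2R,3R)-pentakis(trimethylsilyl) ether of the target F5. Aqueous citric acid/MeOH at rt hydrolyses the silyl ethers to 17.

Further compounds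
F1 | step 6 | [3-geranyl-2,4-bis(methoxymethoxy)-5-prenylphenyl]zinc chloride | CC(C)=CCC/C(C)=C/Cc1c(OCOC)c([Zn]Cl)cc(CC=C(C)C)c1OCOC
F2 | step 6 | (2S)-2-[3-geranyl-2,4-bis(methoxymethoxy)-5-prenylphenyl]-5,7-bis(methoxymethoxy)-4-(trimethylsilyloxy)-2H-chromene | CC(C)=CCC/C(C)=C/Cc1c(OCOC)c(CC=C(C)C)cc([C@H]2Oc3cc(OCOC)cc(OCOC)c3C(O[Si](C)(C)C)=C2)c1OCOC
F3 | step 7 | (2S)-4-(tert-butyldimethylsilyloxy)-2-[3-geranyl-2,4-bis(methoxymethoxy)-5-prenylphenyl]-5,7-bis(methoxymethoxy)-2H-chromene | CC(C)=CCC/C(C)=C/Cc1c(OCOC)c(CC=C(C)C)cc([C@H]2Oc3cc(OCOC)cc(OCOC)c3C(O[Si](C)(C)C(C)(C)C)=C2)c1OCOC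
F4 | step 7 | (2R,3R)-3-(tert-butyldimethylsilyloxy)-2-[3-geranyl-2,4-bis(methoxymethoxy)-5-prenylphenyl]-5,7-bis(methoxymethoxy)chroman-4-one | CC(C)=CCC/C(C)=C/Cc1c(OCOC)c(CC=C(C)C)cc([C@H]2Oc3cc(OCOC)cc(OCOC)c3C(=O)[C@@H]2O[Si](C)(C)C(C)(C)C)c1OCOC
F5 | step 8 | (2R,3R)-2-[3-geranyl-5-prenyl-2,4-bis(trimethylsilyloxy)phenyl]-3,5,7-tris(trimethylsilyloxy)chroman-4-one | CC(C)=CCC/C(C)=C/Cc1c(O[Si](C)(C)C)c(CC=C(C)C)cc([C@H]2Oc3cc(O[Si](C)(C)C)cc(O[Si](C)(C)C)c3C(=O)[C@@H]2O[Si](C)(C)C)c1O[Si](C)(C)C
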